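The earlier runs and the new flask stem from a simulated flask for an exercise, noise included.

Ash cannot end above 75.0% product if each product takes one reagent, because that is its charge, and there reagent is the limiting reagent.

the same everywhere: initiator 9.9 mol%

| charge | starting material | reagent | remark | time |
|---|---|---|---|---|
| violet | 0.45 M (in portions, 4) | 1.5 equiv | run made earlier; portions every 6.0 h |  |
| cedar | 0.30 M (in portions, 4) | 1.50 equiv | the portions of starting material follow each other after 6.0 h, the first at the start | 50 h |
| oak | 0.30 M (in portions, 4) | 3.00 equiv | the portions of starting material follow each other after 6.0 h, the first at the start | 50 h |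
| ash | 0.30 M (in portions, 4) | 0.750 equiv | the portions of starting material follow each other after 6.0 h, the first at the start | 50 h |
| birch | 0.30 M (in portions, 4) | 2.20 equiv | the portions of starting material follow each other after 6.0 h, the first at the start | 50 h |
| elm | 0.30 M (in portions, 4) | 6.00 equiv | the portions of starting material follow each other after 6.0 h, the first at the start | 50 h |
| larch | 0.30 M (in portions, 4) | 1.00 equiv | the portions of starting material follow each other after 6.0 h, the first at the start | 50 h |

- violet (time / h: product / %, starting material / %): 1.50: 14.3, 9.6; 4.00: 18.9, 6.1; 8.00: 29.5, 20.4; 12.0: 36.9, 12.1; 20.0: 54.8, 40.1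

(each reading ± 0.5 percentage points)

- the numbers in the tables scatter with a standard deviation of 0.5 percentage points
- no earlier run changes the charge of initiator; that part of a forecast is a guess

- the flasks by amount of product, in percent of the starting material charged, highest first, at 50 h (cedar / oak / ash / birch / elm / larch)
- the amount of product, in percent of the starting material charged of the flask you put first, at 50 h
- the amount of product, in percent of the starting material charged of the flask you put last, at 50 h

A ceiling is no yield, though. Violet's product climbs from 18.9% to 54.8% between 4.00 h and 20.0 h, a slope of 0.0224 h⁻¹ of the charge, while its starting material moves from 6.1% to 40.1%. Run back to the start, that line leaves a burst of 9.93%, close to the initiator loading of 9.9 mol%.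

So I try a straight line for ash, but it reaches 122%, above the ceiling, and the rate has to fall as reagent goes. I write the balance instead: reagent left equals charge minus product. In violet that takes 131% down to 95.2% of the starting material, and from these two readings I read the spending constant, the share of the remaining reagent used per hour, as 0.0200 h⁻¹.

The objection is that violet ran at 0.45 M and these flasks at 0.30 M. The initiator is charged on the starting material, so if the rate follows it, the constant shrinks to 0.0133 h⁻¹. No run tests that, but I accept it. For ash my balance then gives 41.6%. For elm, which I expect first, the ceiling is the starting material, less the loss seen in violet, whose product and starting material sum to 94.9% at 20.0 h. More reagent gives more product in this reckoning, so I rank by charge.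

The forecast gives elm > oak > birch > cedar > larch > ash, with 96% first and 43% last, and says: “I assume the rate is first order in reagent, which violet alone cannot prove”.

The flasks give elm > oak > birch > cedar > larch > ash, with 95.8% and 55.6%, which is 13 percentage points above the forecast for ash.

    initiator → 2 initiating radical (k = 3.13 × 10⁻⁷ s⁻¹)
    starting material + initiating radical → capped initiator + first chain carrier (k = 25600 L mol⁻¹ s⁻¹)
    reagent + first chain carrier ⇌ product + second chain carrier (K = 2.10, k = 16500 L mol⁻¹ s⁻¹)
    starting material + second chain carrier → by-product + first chain carrier (k = 271 L mol⁻¹ s⁻¹)
    2 first chain carrier → ended chains (k = 5.00 × 10⁷ L mol⁻¹ s⁻¹)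
    2 starting material → homo dimer (k = 4.84 × 10⁻⁸ L mol⁻¹ s⁻¹)
    starting material ⇌ dormant form (K = 24.6, k = 2.72 × 10⁻⁶ s⁻¹)

Ash keeps 26% of its reagent at 50 h, so its spending constant, on average over the run, is 0.0270 h⁻¹, above the scaled 0.0133 h⁻¹. The neighbour, elm's recipe with 1.50 equiv of reagent, keeps 49%, which gives 0.0142 h⁻¹. Ash's constant is twice that, on half the reagent charge. The neighbour's balance gives reagent spent equal to 76.5% of the starting material charged, and it holds 76.4% product.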